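The retrosynthesis cuts the lactam N–C(=O) bond (ring D) and the N–CH2 bond at the bridgehead CH (ring E). With CH2OAc read as a reduced CO2H, it then cuts the bond between C-q and the bridgehead CH of seven-membered ring C. The side chain leaves C-q at its first CH2, and ring B opens at its C=C (aldol).
The enabling feature is that C-q (quaternary, shared by rings C, D and E) carries a latent carboxyl carbon (CH2OAc) and is bonded to the bridgehead CH. Placing a C=C next to that CH and an O on the ring-C carbon attached to ring B gives the retron of an Ireland–Claisen shift of a seven-membered lactone.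
In the forward direction ring A is bought as a cyclopentanone beta-keto ester and ring B is closed by aldol condensation. The lactone follows by Yamaguchi closure, fragment 2 is joined by lactone alkylation, and ring C forms in the [3,3] shift. Ring E is then closed by Mitsunobu N-alkylation and ring D by lactamisation.
C-alpha is set by phase-transfer catalysis, and the ring-fusion CH is relayed from it by anti conjugate addition and anti allylation. The carbinol comes from zinc-catalysed alkynylation, and C-q and the bridgehead CH come from the carbinol and the Z alkene through a boat. The ring-A ester carbon is set by convex-face protonation after the shift; CH(OH) comes from allylboration and CH(CH3) from the chiral pool.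

Key step: step 19

Labels:
- C-alpha is the quaternary ring-A carbon that becomes the lactam alpha carbon.
- C-q is the quaternary carbon bearing CH2OAc.
- Ring A is the cyclopentane with CO2Me, ring B the cyclopentene, ring C the seven-membered carbocycle, ring D the six-membered lactam and ring E the nine-membered azacycle.

Remarks:
- 32 is drawn as one epimer at the lactone alpha carbon; both epimers give the same ketene acetal 33.
- The ring-A ester is carried trans to the ring-B CH2 on purpose until step 19, where it is enolised and re-set.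

Step 1
Reactants: 1 methyl 2-oxocyclopentane-1-carboxylate; 2 tert-butyl bromoacetate
Product: 3 methyl (S)-1-(2-tert-butoxy-2-oxoethyl)-2-oxocyclopentane-1-carboxylate
Conditions: chiral N-spiro bis(binaphthyl)ammonium bromide (1 mol %, antipode that leaves the Si face open), K2CO3, toluene, −20 °C
Reagents that add atoms: tert-butyl bromoacetate (2), BrCC(=O)OC(C)(C)C
Why: Asymmetric phase-transfer alkylation of cyclic beta-keto esters is well established, and the chiral ammonium enolate ion pair exposes only the Si face of the enolate carbon, which sets C-alpha as S.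

Step 2
Reactants: 3 methyl (S)-1-(2-tert-butoxy-2-oxoethyl)-2-oxocyclopentane-1-carboxylate
Product: 5 methyl (S)-1-(2-tert-butoxy-2-oxoethyl)-2-oxocyclopent-3-ene-1-carboxylate, via silyl enol ether 4 (not isolated)
Conditions: LiN(SiMe3)2, Me3SiCl, THF, −78 °C; then Pd(OAc)2 (10 mol %), O2 (1 atm), DMSO, rt
Reagents that add atoms: none
Why: In this Saegusa–Ito oxidation the ketone can enolise only away from quaternary C-alpha, so silylation and palladium-mediated beta-hydride loss give a single enone and leave C-alpha untouched.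

Step 3
Reactants: 5 methyl (S)-1-(2-tert-butoxy-2-oxoethyl)-2-oxocyclopent-3-ene-1-carboxylate; 6 tris(methylthio)methane; 7 allyl iodide
Product: 9 methyl (1S,3R,4S)-3-allyl-1-(2-tert-butoxy-2-oxoethyl)-2-oxo-4-[tris(methylthio)methyl]cyclopentane-1-carboxylate, via lithium enolate 8 (not isolated)
Conditions: 6, n-BuLi, THF, −78 °C; add 5; then 7, DMPU, −78 to −30 °C
Reagents that add atoms: tris(methylthio)methane (6), CSC(SC)SC; allyl iodide (7), C=CCI
Why: This is conjugate addition of a carboxyl anion equivalent followed by enolate trapping (three-component coupling), in which the bulky nucleophile adds to the enone face opposite the CH2CO2tBu arm (the larger substituent on C-alpha and the axial one in the lithium chelate of the beta-keto ester) and allyl iodide then enters anti to the new C(SMe)3 group, so the allyl group ends cis to the arm as the ring-fusion carbon requires.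

Step 4
Reactants: 9 methyl (1S,3R,4S)-3-allyl-1-(2-tert-butoxy-2-oxoethyl)-2-oxo-4-[tris(methylthio)methyl]cyclopentane-1-carboxylate
Product: 10 dimethyl (1S,3S,4R)-4-allyl-1-(2-tert-butoxy-2-oxoethyl)-5-oxocyclopentane-1,3-dicarboxylate
Conditions: HgCl2, HgO, MeOH–H2O 12:1, rt
Reagents that add atoms: methanol, CO; water, O
Why: Thiophilic solvolysis of the trithioorthoester (orthothioester methanolysis) gives the methyl ester without touching the alkene, the tert-butyl ester or the stereocentres.

Step 5
Reactants: 10 dimethyl (1S,3S,4R)-4-allyl-1-(2-tert-butoxy-2-oxoethyl)-5-oxocyclopentane-1,3-dicarboxylate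
Product: 11 dimethyl (1S,3S,4R)-1-(2-tert-butoxy-2-oxoethyl)-5-oxo-4-(4-oxobutyl)cyclopentane-1,3-dicarboxylate
Conditions: Rh(acac)(CO)2 (1 mol %), Xantphos, CO/H2 1:1 (20 bar), toluene, 70 °C
Reagents that add atoms: carbon monoxide, [C-]#[O+]
Why: Rhodium-catalysed hydroformylation with a wide-bite-angle diphosphine puts the formyl group on the terminal carbon of the monosubstituted alkene and so supplies the future carbinol carbon.

Step 6
Reactants: 11 dimethyl (1S,3S,4R)-1-(2-tert-butoxy-2-oxoethyl)-5-oxo-4-(4-oxobutyl)cyclopentane-1,3-dicarboxylate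
Product: 13 dimethyl (1S,3S,3aR)-1-(2-tert-butoxy-2-oxoethyl)-6-formyl-1,2,3,3a,4,5-hexahydropentalene-1,3-dicarboxylate, via aldol adduct 12 (not isolated)
Conditions: dibenzylammonium trifluoroacetate, toluene, 60 °C
Reagents that add atoms: none
Why: Amine-salt-promoted intramolecular aldol condensation of a 1,6-keto aldehyde closes ring B and dehydrates to the tetrasubstituted enal, and the ring-fusion centre holds because its chain is already trans to the neighbouring ester.

Step 7
Reactants: 13 dimethyl (1S,3S,3aR)-1-(2-tert-butoxy-2-oxoethyl)-6-formyl-1,2,3,3a,4,5-hexahydropentalene-1,3-dicarboxylate; 14 benzyl propargyl ether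
Product: 15 dimethyl (1S,3S,3aR)-6-[(S)-4-(benzyloxy)-1-hydroxybut-2-yn-1-yl]-1-(2-tert-butoxy-2-oxoethyl)-1,2,3,3a,4,5-hexahydropentalene-1,3-dicarboxylate
Conditions: 14, ZnMe2, ProPhenol ligand (20 mol %, antipode for Si-face attack), Ph3PO, toluene, 4 °C
Reagents that add atoms: benzyl propargyl ether (14), C#CCOCc1ccccc1
Why: Catalytic asymmetric alkynylation of an unsaturated aldehyde with the dinuclear zinc–ProPhenol catalyst delivers the alkynyl group to the Si face of the formyl group and sets the S carbinol under catalyst control.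

Step 8
Reactants: 15 dimethyl (1S,3S,3aR)-6-[(S)-4-(benzyloxy)-1-hydroxybut-2-yn-1-yl]-1-(2-tert-butoxy-2-oxoethyl)-1,2,3,3a,4,5-hexahydropentalene-1,3-dicarboxylate
Product: 17 2-[(1S,3S,3aR)-6-[(S)-4-(benzyloxy)-1-hydroxybut-2-yn-1-yl]-1,3-bis(methoxycarbonyl)-1,2,3,3a,4,5-hexahydropentalen-1-yl]acetic acid, via bis(trimethylsilyl) derivative 16 (not isolated)
Conditions: Me3SiOTf, 2,6-lutidine, CH2Cl2, 0 °C; then aq. citric acid, THF
Reagents that add atoms: none
Why: Silyl triflate with a hindered pyridine cleaves the tert-butyl ester through its silyl ester under non-protic conditions (silylative ester cleavage), so the ionisable allylic and propargylic alcohol, masked in passing as its silyl ether, and both methyl esters survive.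

Step 9
Reactants: 17 2-[(1S,3S,3aR)-6-[(S)-4-(benzyloxy)-1-hydroxybut-2-yn-1-yl]-1,3-bis(methoxycarbonyl)-1,2,3,3a,4,5-hexahydropentalen-1-yl]acetic acid
Product: 19 alkynyl lactone (diquinane-fused seven-membered lactone O–C(=O)–CH2–C-alpha–C=C–CH with the S carbinol carbon bearing 3-(benzyloxy)prop-1-ynyl), via mixed anhydride 18 (not isolated)
Conditions: 2,4,6-Cl3C6H2COCl, Et3N, THF, rt; then DMAP, toluene (2 mM), 60 °C
Reagents that add atoms: none
Why: Yamaguchi lactonisation is helped by the cis alkene and the quaternary centre in the chain, whereas the six-membered lactone with the C-alpha ester would have to span the wide exocyclic angle between rings A and B and uses an unactivated hindered ester.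

Step 10
Reactants: 19 alkynyl lactone
Product: 20 Z-alkenyl lactone (as 19 with a (Z)-3-(benzyloxy)prop-1-enyl group cis to the C-alpha CO2Me across the lactone ring)
Conditions: H2 (1 atm), Pd/CaCO3 poisoned with Pb(OAc)2, quinoline, EtOAc, rt
Reagents that add atoms: none
Why: Semihydrogenation of the alkyne over poisoned palladium is a syn addition and gives only the Z alkene that the key step needs.

Step 11
Reactants: 21 (S)-3-bromo-2-methylpropan-1-ol; 22 benzylamine
Product: 23 (R)-3-(benzylamino)-2-methylpropan-1-ol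
Conditions: 22 (3 equiv), EtOH, 78 °C
Reagents that add atoms: benzylamine (22), NCc1ccccc1
Why: SN2 displacement of the primary bromide by excess amine does not touch the methyl-bearing stereocentre taken from the chiral pool (the descriptor changes by priority only).

Step 12
Reactants: 23 (R)-3-(benzylamino)-2-methylpropan-1-ol
Product: 24 benzyl (R)-benzyl(3-hydroxy-2-methylpropyl)carbamate
Conditions: PhCH2OCOCl, NaHCO3, CH2Cl2–H2O, 0 °C
Reagents that add atoms: benzyl chloroformate, O=C(Cl)OCc1ccccc1
Why: Schotten–Baumann carbamate formation removes the nucleophilicity of nitrogen, which would otherwise close a piperidinium ring onto the later iodide, and both N-substituents fall to one hydrogenolysis.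

Step 13
Reactants: 24 benzyl (R)-benzyl(3-hydroxy-2-methylpropyl)carbamate
Product: 25 benzyl (R)-benzyl(2-methyl-3-oxopropyl)carbamate
Conditions: TEMPO (10 mol %), PhI(OAc)2, CH2Cl2, rt
Reagents that add atoms: none
Why: Nitroxyl-catalysed oxidation stops at the aldehyde under nearly neutral conditions that do not epimerise the alpha-methyl centre.

Step 14
Reactants: 25 benzyl (R)-benzyl(2-methyl-3-oxopropyl)carbamate
Product: 26 benzyl benzyl[(2R,3R)-3-hydroxy-2-methylhex-5-en-1-yl]carbamate
Conditions: (+)-Ipc2B(allyl), Et2O, −78 °C; then NaOH, H2O2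
Reagents that add atoms: (+)-B-allyldiisopinocampheylborane, C=CCB(C1CC2CC(C1C)C2(C)C)C1CC2CC(C1C)C2(C)C
Why: Brown allylboration through a closed chair transition state is reagent controlled, and the borane derived from (−)-alpha-pinene gives the R carbinol, syn to the methyl group.

Step 15
Reactants: 26 benzyl benzyl[(2R,3R)-3-hydroxy-2-methylhex-5-en-1-yl]carbamate
Product: 27 benzyl benzyl[(2R,3R)-3-(tert-butyldimethylsilyloxy)-2-methylhex-5-en-1-yl]carbamate
Conditions: t-BuMe2SiOTf, 2,6-lutidine, CH2Cl2, 0 °C
Reagents that add atoms: tert-butyldimethylsilyl triflate, CC(C)(C)[Si](C)(C)OS(=O)(=O)C(F)(F)F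
Why: Silyl ether formation protects the secondary alcohol with a group that withstands amide bases, borane, hydrogenation and thiolate and is removed last by fluoride.

Step 16
Reactants: 27 benzyl benzyl[(2R,3R)-3-(tert-butyldimethylsilyloxy)-2-methylhex-5-en-1-yl]carbamate
Product: 29 benzyl benzyl[(2R,3R)-3-(tert-butyldimethylsilyloxy)-5-hydroxy-2-methylpentyl]carbamate, via aldehyde 28 (not isolated)
Conditions: O3, CH2Cl2–MeOH, −78 °C; then NaBH4, −78 °C to rt
Reagents that add atoms: ozone, [O-][O+]=O
Why: Ozonolysis with reductive work-up removes the terminal carbon of the only alkene and gives the two-carbon spacer as a primary alcohol, with nitrogen protected from ozone as its carbamate.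

Step 17
Reactants: 29 benzyl benzyl[(2R,3R)-3-(tert-butyldimethylsilyloxy)-5-hydroxy-2-methylpentyl]carbamate
Product: 30 benzyl benzyl[(2R,3R)-3-(tert-butyldimethylsilyloxy)-5-iodo-2-methylpentyl]carbamate
Conditions: I2, PPh3, imidazole, CH2Cl2, 0 °C
Reagents that add atoms: iodine, II
Why: Appel-type iodination converts the unhindered primary alcohol into the iodide under neutral conditions that spare the silyl ether and the carbamate.

Step 18
Reactants: 20 Z-alkenyl lactone; 30 benzyl benzyl[(2R,3R)-3-(tert-butyldimethylsilyloxy)-5-iodo-2-methylpentyl]carbamate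
Product: 32 side-chain lactone (20 carrying at the lactone alpha carbon the (3R,4R)-5-[benzyl(benzyloxycarbonyl)amino]-3-(tert-butyldimethylsilyloxy)-4-methylpentyl chain), via lactone enolate 31 (not isolated)
Conditions: LiN(SiMe3)2 (1.05 equiv), THF, −78 °C; 30, DMPU, −78 to −40 °C
Reagents that add atoms: iodide 30, ICC[C@@H](O[Si](C)(C)C(C)(C)C)[C@H](C)CN(Cc1ccccc1)C(=O)OCc1ccccc1
Why: In this lactone enolate alkylation the ring-locked ester geometry makes the lactone CH2 clearly more acidic than the tertiary C–H of the ring-A ester, so one equivalent of base enolises only the lactone, and the new centre needs no control because it becomes planar in the next step.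

Step 19
Reactants: 32 side-chain lactone
Product: 35 tricyclic acid (rings A, B and C with a ring-C diene; C-q bears CO2H and the side chain; the bridgehead CH bears CH2OBn; the ring-A ester is now cis to the ring-B CH2), via bis(silyl ketene acetal) 33 (not isolated), via rearranged silyl ester 34 (not isolated)
Conditions: LDA (4 equiv), Me3SiCl–Et3N, THF–DMPU, −78 to 0 °C; toluene, 90 °C; then aq. citric acid, THF, 0 °C
Reagents that add atoms: none
Why: LDA with Me3SiCl present turns both enolisable carbonyl groups of 32 into silyl ketene acetals (33), and on heating the ring ketene acetal C=C, the ring oxygen, the carbinol carbon and the Z alkene undergo a concerted suprafacial [3,3] shift that makes the C-q–CH bond and breaks the doubly allylic C–O bond; this is the Ireland–Claisen rearrangement of an alkenyl lactone, a known route from lactones to cycloalkenecarboxylic acids. Ring C closes by ring switch and not by cyclisation of a chain: C(=O)–O leave the seven-membered ring while the two alkene carbons enter it, and because C-alpha and the ring-B alkene carbon tie both termini together only the boat transition state can be reached. C-q is set by the carbinol configuration, since the alkenyl arm lies on the lactone face that also carries the C-alpha ester and can reach only that face of the ring-fixed ketene acetal, and the bridgehead CH follows from the Z geometry, which in the boat places CH2OBn over the C-alpha ester. The ring-A ester carbon is set last, when acidic hydrolysis protonates its ketene acetal from the convex face of the diquinane (the face of the ring-fusion H) and so turns the ester to the concave face as in the target. The step needs the shift to outrun ionisation of the doubly allylic ester, which the electron-rich ketene acetal and the weak C–O bond favour, while the other allyl unit (the ring-B alkene) cannot take part because its new bond would close a three-membered ring, and silyl ester formation makes the shift irreversible.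

Step 20
Reactants: 35 tricyclic acid
Product: 36 dihydro acid (35 with the disubstituted ring-C alkene saturated)
Conditions: H2 (4 bar), RhCl(PPh3)3 (10 mol %), benzene–EtOH, rt
Reagents that add atoms: none
Why: Homogeneous hydrogenation with RhCl(PPh3)3 reduces cis-disubstituted alkenes and leaves tetrasubstituted alkenes, benzyl ethers and carbamates alone, so only the alkene made in the rearrangement is saturated and no 1,4-addition to the diene is expected.

Step 21
Reactants: 36 dihydro acid
Product: 37 neopentyl alcohol (C-q bears CH2OH)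
Conditions: BH3·THF, THF, 0 °C to rt; MeOH
Reagents that add atoms: none
Why: Borane reduces a carboxylic acid through its acyloxyborane faster than esters, carbamates or a shielded tetrasubstituted alkene, and the new CH2OH is held anti to the C-alpha ester across the C-q–C-alpha bond by ring C and so cannot lactonise.

Step 22
Reactants: 37 neopentyl alcohol
Product: 38 acetate (C-q bears CH2OAc)
Conditions: Ac2O, DMAP, pyridine, rt
Reagents that add atoms: acetic anhydride, CC(=O)OC(C)=O
Why: DMAP-catalysed acylation esterifies the only free hydroxyl group, even though it is neopentyl.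

Step 23
Reactants: 38 acetate
Product: 39 amino alcohol (free CH2OH on the bridgehead CH and free NH2 at the chain end)
Conditions: H2 (1 atm), Pd(OH)2/C, EtOH, rt
Reagents that add atoms: none
Why: Hydrogenolysis cleaves the benzyl ether, the benzyl carbamate and then the N-benzyl group in one operation, while the tetrasubstituted alkene is too hindered to be reduced.

Step 24
Reactants: 39 amino alcohol
Product: 40 2-nitrobenzenesulfonamide alcohol
Conditions: 2-O2NC6H4SO2Cl, Et3N, CH2Cl2, 0 °C
Reagents that add atoms: 2-nitrobenzenesulfonyl chloride, O=S(=O)(Cl)c1ccccc1[N+](=O)[O-]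
Why: Chemoselective N-sulfonylation works because the primary amine far outpaces the hindered primary alcohol, and it gives an N–H acidic enough for Mitsunobu alkylation.

Step 25
Reactants: 40 2-nitrobenzenesulfonamide alcohol
Product: 41 nine-membered N-sulfonyl azacycle (ring E closed)
Conditions: PPh3, DIAD, toluene (3 mM), rt to 50 °C
Reagents that add atoms: none
Why: In the Fukuyama–Mitsunobu cyclisation the acidic sulfonamide is alkylated by the activated primary alcohol, a protocol established for eight- to ten-membered cyclic amines, and high dilution suppresses dimers.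

Step 26
Reactants: 41 nine-membered N-sulfonyl azacycle
Product: 43 silyl-protected pentacyclic lactam, via secondary amine 42 (not isolated)
Conditions: PhSH, K2CO3, MeCN, rt; filter; then 2-hydroxypyridine, toluene, 90 °C
Reagents that add atoms: none
Why: Thiolate removes the sulfonyl group by nucleophilic aromatic substitution through a Meisenheimer adduct, and the freed secondary amine, whose CH2–CH arm is held gauche to the C-alpha ester, closes six-membered ring D by lactamisation.

Step 27
Reactants: 43 silyl-protected pentacyclic lactam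
Product: 44 CNP0296366.1
Conditions: HF·pyridine, THF, 0 °C to rt
Reagents that add atoms: none
Why: Fluoride-mediated desilylation frees the secondary alcohol without touching the acetate, the methyl ester, the lactam or the epimerisable ring-A ester carbon.

Compound list
1 | methyl 2-oxocyclopentane-1-carboxylate | COC(=O)C1CCCC1=O | starting material
2 | tert-butyl bromoacetate | BrCC(=O)OC(C)(C)C | starting material
3 | methyl (S)-1-(2-tert-butoxy-2-oxoethyl)-2-oxocyclopentane-1-carboxylate | COC(=O)[C@]1(CC(=O)OC(C)(C)C)CCCC1=O | intermediate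
4 | trimethylsilyl enol ether of 3 | COC(=O)[C@]1(CC(=O)OC(C)(C)C)CCC=C1O[Si](C)(C)C | intermediate
5 | methyl (S)-1-(2-tert-butoxy-2-oxoethyl)-2-oxocyclopent-3-ene-1-carboxylate | COC(=O)[C@]1(CC(=O)OC(C)(C)C)CC=CC1=O | intermediate
6 | tris(methylthio)methane | CSC(SC)SC | starting material
7 | allyl iodide | C=CCI | starting material
8 | lithium enolate from conjugate addition to 5 | COC(=O)[C@]1(CC(=O)OC(C)(C)C)C[C@H](C(SC)(SC)SC)C=C1[O-].[Li+] | intermediate
9 | methyl (1S,3R,4S)-3-allyl-1-(2-tert-butoxy-2-oxoethyl)-2-oxo-4-[tris(methylthio)methyl]cyclopentane-1-carboxylate | COC(=O)[C@]1(CC(=O)OC(C)(C)C)C[C@H](C(SC)(SC)SC)[C@@H](CC=C)C1=O | intermediate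
10 | dimethyl (1S,3S,4R)-4-allyl-1-(2-tert-butoxy-2-oxoethyl)-5-oxocyclopentane-1,3-dicarboxylate | COC(=O)[C@]1(CC(=O)OC(C)(C)C)C[C@H](C(=O)OC)[C@@H](CC=C)C1=O | intermediate
11 | dimethyl (1S,3S,4R)-1-(2-tert-butoxy-2-oxoethyl)-5-oxo-4-(4-oxobutyl)cyclopentane-1,3-dicarboxylate | COC(=O)[C@]1(CC(=O)OC(C)(C)C)C[C@H](C(=O)OC)[C@@H](CCCC=O)C1=O | intermediate
12 | bicyclic aldol adduct (new carbinol and formyl-bearing centres undefined) | COC(=O)[C@H]1C[C@@](CC(=O)OC(C)(C)C)(C(=O)OC)C3(O)C(C=O)CC[C@@H]31 | intermediate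
13 | dimethyl (1S,3S,3aR)-1-(2-tert-butoxy-2-oxoethyl)-6-formyl-1,2,3,3a,4,5-hexahydropentalene-1,3-dicarboxylate | COC(=O)[C@H]1C[C@@](CC(=O)OC(C)(C)C)(C(=O)OC)C3=C(C=O)CC[C@@H]31 | intermediate
14 | benzyl propargyl ether | C#CCOCc1ccccc1 | starting material
15 | dimethyl (1S,3S,3aR)-6-[(S)-4-(benzyloxy)-1-hydroxybut-2-yn-1-yl]-1-(2-tert-butoxy-2-oxoethyl)-1,2,3,3a,4,5-hexahydropentalene-1,3-dicarboxylate | COC(=O)[C@H]1C[C@@](CC(=O)OC(C)(C)C)(C(=O)OC)C3=C(CC[C@@H]31)[C@H](C#CCOCc4ccccc4)O | intermediate
16 | trimethylsilyl ester and trimethylsilyl ether of 17 | COC(=O)[C@H]1C[C@@](CC(=O)O[Si](C)(C)C)(C(=O)OC)C3=C(CC[C@@H]31)[C@H](C#CCOCc4ccccc4)O[Si](C)(C)C | intermediate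
17 | 2-[(1S,3S,3aR)-6-[(S)-4-(benzyloxy)-1-hydroxybut-2-yn-1-yl]-1,3-bis(methoxycarbonyl)-1,2,3,3a,4,5-hexahydropentalen-1-yl]acetic acid | COC(=O)[C@H]1C[C@@](CC(=O)O)(C(=O)OC)C3=C(CC[C@@H]31)[C@H](C#CCOCc4ccccc4)O | intermediate
18 | mixed anhydride of 17 with 2,4,6-trichlorobenzoic acid | COC(=O)[C@H]1C[C@@](CC(=O)OC(=O)c5c(Cl)cc(Cl)cc5Cl)(C(=O)OC)C3=C(CC[C@@H]31)[C@H](C#CCOCc4ccccc4)O | intermediate
19 | alkynyl lactone (diquinane-fused seven-membered lactone, S carbinol carbon) | COC(=O)[C@H]1C[C@@]2(C(=O)OC)C3=C(CC[C@@H]31)[C@H](C#CCOCc4ccccc4)OC(=O)C2 | intermediate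
20 | Z-alkenyl lactone (alkenyl group cis to the C-alpha ester across the lactone) | COC(=O)[C@H]1C[C@@]2(C(=O)OC)C3=C(CC[C@@H]31)[C@H](/C=C\COCc4ccccc4)OC(=O)C2 | intermediate
21 | (S)-3-bromo-2-methylpropan-1-ol | OC[C@H](C)CBr | starting material
22 | benzylamine | NCc1ccccc1 | starting material
23 | (R)-3-(benzylamino)-2-methylpropan-1-ol | OC[C@H](C)CNCc1ccccc1 | intermediate
24 | benzyl (R)-benzyl(3-hydroxy-2-methylpropyl)carbamate | OC[C@H](C)CN(Cc1ccccc1)C(=O)OCc1ccccc1 | intermediate
25 | benzyl (R)-benzyl(2-methyl-3-oxopropyl)carbamate | O=C[C@H](C)CN(Cc1ccccc1)C(=O)OCc1ccccc1 | intermediate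
26 | benzyl benzyl[(2R,3R)-3-hydroxy-2-methylhex-5-en-1-yl]carbamate | C=CC[C@@H](O)[C@H](C)CN(Cc1ccccc1)C(=O)OCc1ccccc1 | intermediate
27 | benzyl benzyl[(2R,3R)-3-(tert-butyldimethylsilyloxy)-2-methylhex-5-en-1-yl]carbamate | C=CC[C@@H](O[Si](C)(C)C(C)(C)C)[C@H](C)CN(Cc1ccccc1)C(=O)OCc1ccccc1 | intermediate
28 | benzyl benzyl[(2R,3R)-3-(tert-butyldimethylsilyloxy)-2-methyl-5-oxopentyl]carbamate | O=CC[C@@H](O[Si](C)(C)C(C)(C)C)[C@H](C)CN(Cc1ccccc1)C(=O)OCc1ccccc1 | intermediate
29 | benzyl benzyl[(2R,3R)-3-(tert-butyldimethylsilyloxy)-5-hydroxy-2-methylpentyl]carbamate | OCC[C@@H](O[Si](C)(C)C(C)(C)C)[C@H](C)CN(Cc1ccccc1)C(=O)OCc1ccccc1 | intermediate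
30 | benzyl benzyl[(2R,3R)-3-(tert-butyldimethylsilyloxy)-5-iodo-2-methylpentyl]carbamate | ICC[C@@H](O[Si](C)(C)C(C)(C)C)[C@H](C)CN(Cc1ccccc1)C(=O)OCc1ccccc1 | intermediate
31 | lithium enolate of lactone 20 | COC(=O)[C@H]1C[C@@]2(C(=O)OC)C3=C(CC[C@@H]31)[C@H](/C=C\COCc4ccccc4)OC([O-])=C2.[Li+] | intermediate
32 | side-chain lactone, precursor of the key step (one epimer at the lactone alpha carbon drawn) | COC(=O)[C@H]1C[C@@]2(C(=O)OC)C3=C(CC[C@@H]31)[C@H](/C=C\COCc4ccccc4)OC(=O)[C@@H]2CC[C@@H](O[Si](C)(C)C(C)(C)C)[C@H](C)CN(Cc4ccccc4)C(=O)OCc4ccccc4 | intermediate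
33 | bis(trimethylsilyl ketene acetal) of 32 | COC(O[Si](C)(C)C)=C1C[C@@]2(C(=O)OC)C3=C(CC[C@@H]31)[C@H](/C=C\COCc4ccccc4)OC(O[Si](C)(C)C)=C2CC[C@@H](O[Si](C)(C)C(C)(C)C)[C@H](C)CN(Cc4ccccc4)C(=O)OCc4ccccc4 | intermediate
34 | rearranged trimethylsilyl ester that still carries the ring-A ketene acetal | COC(O[Si](C)(C)C)=C1C[C@@]2(C(=O)OC)C3=C(CC[C@@H]31)C=C[C@H](COCc4ccccc4)[C@]2(C(=O)O[Si](C)(C)C)CC[C@@H](O[Si](C)(C)C(C)(C)C)[C@H](C)CN(Cc4ccccc4)C(=O)OCc4ccccc4 | intermediate
35 | tricyclic acid, product of the key step | COC(=O)[C@@H]1C[C@@]2(C(=O)OC)C3=C(CC[C@@H]31)C=C[C@H](COCc4ccccc4)[C@]2(C(=O)O)CC[C@@H](O[Si](C)(C)C(C)(C)C)[C@H](C)CN(Cc4ccccc4)C(=O)OCc4ccccc4 | intermediate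
36 | dihydro acid | COC(=O)[C@@H]1C[C@@]2(C(=O)OC)C3=C(CC[C@@H]31)CC[C@H](COCc4ccccc4)[C@]2(C(=O)O)CC[C@@H](O[Si](C)(C)C(C)(C)C)[C@H](C)CN(Cc4ccccc4)C(=O)OCc4ccccc4 | intermediate
37 | neopentyl alcohol | COC(=O)[C@@H]1C[C@@]2(C(=O)OC)C3=C(CC[C@@H]31)CC[C@H](COCc4ccccc4)[C@]2(CO)CC[C@@H](O[Si](C)(C)C(C)(C)C)[C@H](C)CN(Cc4ccccc4)C(=O)OCc4ccccc4 | intermediate
38 | acetate | COC(=O)[C@@H]1C[C@@]2(C(=O)OC)C3=C(CC[C@@H]31)CC[C@H](COCc4ccccc4)[C@]2(COC(C)=O)CC[C@@H](O[Si](C)(C)C(C)(C)C)[C@H](C)CN(Cc4ccccc4)C(=O)OCc4ccccc4 | intermediate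
39 | amino alcohol | COC(=O)[C@@H]1C[C@@]2(C(=O)OC)C3=C(CC[C@@H]31)CC[C@H](CO)[C@]2(COC(C)=O)CC[C@@H](O[Si](C)(C)C(C)(C)C)[C@H](C)CN | intermediate
40 | 2-nitrobenzenesulfonamide alcohol | COC(=O)[C@@H]1C[C@@]2(C(=O)OC)C3=C(CC[C@@H]31)CC[C@H](CO)[C@]2(COC(C)=O)CC[C@@H](O[Si](C)(C)C(C)(C)C)[C@H](C)CNS(=O)(=O)c4ccccc4[N+](=O)[O-] | intermediate
41 | nine-membered N-(2-nitrobenzenesulfonyl) azacycle | COC(=O)[C@@H]1C[C@@]2(C(=O)OC)C3=C(CC[C@@H]31)CC[C@@H]4CN(S(=O)(=O)c5ccccc5[N+](=O)[O-])C[C@@H](C)[C@H](O[Si](C)(C)C(C)(C)C)CC[C@]24COC(C)=O | intermediate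
42 | nine-membered secondary amine | COC(=O)[C@@H]1C[C@@]2(C(=O)OC)C3=C(CC[C@@H]31)CC[C@@H]4CNC[C@@H](C)[C@H](O[Si](C)(C)C(C)(C)C)CC[C@]24COC(C)=O | intermediate
43 | silyl-protected pentacyclic lactam | COC(=O)[C@@H]1C[C@@]23C(=O)N4C[C@@H](CCC5=C2[C@@H]1CC5)[C@]3(COC(C)=O)CC[C@@H](O[Si](C)(C)C(C)(C)C)[C@H](C)C4 | intermediate
44 | CNP0296366.1 | COC(=O)[C@@H]1C[C@@]23C(=O)N4C[C@@H](CCC5=C2[C@@H]1CC5)[C@]3(COC(C)=O)CC[C@@H](O)[C@H](C)C4 | target

Total step count: 27.
Longest linear sequence: 20 steps (steps 1–10 and 18–27).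

Steps most likely to fail

Step 19. Deprotonation of the tertiary C–H next to quaternary C-alpha may be too slow. The doubly allylic ester could then ionise or fragment before the ketene acetal forms, and protonation of the ring-A ketene acetal may lack facial selectivity.
The fallback forms the ring ketene acetal by conjugate hydrosilylation instead of deprotonation. It sets out from lactone 20, together with aldehyde 28 isolated by a Me2S work-up of the ozonolysis of 27. Enolate 31 adds to 28 to give beta-hydroxy lactone F1. MsCl and Et3N give mesylate F2, and DBU eliminates it to alkylidene lactone F3. With [(Ph3P)CuH]6 as catalyst and PhMe2SiH in toluene, 1,4-hydrosilylation gives ring silyl ketene acetal F4. On heating, F4 undergoes the same [3,3] shift to silyl ester F5, and mild acid gives trans-ester acid F6. LDA (3 equiv) at −78 °C converts F6 into dilithium enolate carboxylate F7, and a cold quench with a hindered phenol protonates it from the convex face. The sequence comes back to the route at 35.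

Step 3. The 1,3-induction from C-alpha may give poor facial selectivity in the conjugate addition, and the error would pass on to the ring-fusion carbon.
The fallback puts this centre under catalyst control and sets out from enone 5. Rhodium-catalysed asymmetric 1,4-addition of potassium vinyltrifluoroborate, using [Rh(cod)Cl]2 and the BINAP antipode that attacks anti to the arm, gives vinyl ketone F8. Ozonolysis in methanolic NaOH turns the vinyl group directly into the methyl ester of keto triester F9. LiN(SiMe3)2 gives lithium enolate F10, which can form only towards the ring-fusion carbon. Allyl iodide enters anti to the ester, and the sequence comes back to the route at 10.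

Step 25. Closure of the nine-membered ring by displacement at a beta-branched CH2 may lose to dimerisation or to elimination of the activated alcohol.
The fallback closes ring E by reductive amination and sets out from 40. TEMPO and PhI(OAc)2 give sulfonamide aldehyde F11. PhSH with K2CO3 frees amino aldehyde F12, which condenses to nine-membered cyclic imine F13. NaBH(OAc)3, added at once so that the centre next to the formyl group has little time to epimerise, reduces F13. The sequence comes back to the route at amine 42, which lactamises to 43 as in step 26.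

Further compounds
F1 | step 19 | beta-hydroxy lactone (two new centres undefined) | COC(=O)[C@H]1C[C@@]2(C(=O)OC)C3=C(CC[C@@H]31)[C@H](/C=C\COCc4ccccc4)OC(=O)C2C(O)C[C@@H](O[Si](C)(C)C(C)(C)C)[C@H](C)CN(Cc4ccccc4)C(=O)OCc4ccccc4
F2 | step 19 | mesylate of F1 | COC(=O)[C@H]1C[C@@]2(C(=O)OC)C3=C(CC[C@@H]31)[C@H](/C=C\COCc4ccccc4)OC(=O)C2C(OS(C)(=O)=O)C[C@@H](O[Si](C)(C)C(C)(C)C)[C@H](C)CN(Cc4ccccc4)C(=O)OCc4ccccc4
F3 | step 19 | alkylidene lactone (either geometry of the new alkene) | COC(=O)[C@H]1C[C@@]2(C(=O)OC)C3=C(CC[C@@H]31)[C@H](/C=C\COCc4ccccc4)OC(=O)C2=CC[C@@H](O[Si](C)(C)C(C)(C)C)[C@H](C)CN(Cc4ccccc4)C(=O)OCc4ccccc4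
F4 | step 19 | ring dimethylphenylsilyl ketene acetal | COC(=O)[C@H]1C[C@@]2(C(=O)OC)C3=C(CC[C@@H]31)[C@H](/C=C\COCc4ccccc4)OC(O[Si](C)(C)c5ccccc5)=C2CC[C@@H](O[Si](C)(C)C(C)(C)C)[C@H](C)CN(Cc4ccccc4)C(=O)OCc4ccccc4
F5 | step 19 | rearranged dimethylphenylsilyl ester | COC(=O)[C@H]1C[C@@]2(C(=O)OC)C3=C(CC[C@@H]31)C=C[C@H](COCc4ccccc4)[C@]2(C(=O)O[Si](C)(C)c5ccccc5)CC[C@@H](O[Si](C)(C)C(C)(C)C)[C@H](C)CN(Cc4ccccc4)C(=O)OCc4ccccc4
F6 | step 19 | trans-ester acid (epimer of 35 at the ring-A ester carbon) | COC(=O)[C@H]1C[C@@]2(C(=O)OC)C3=C(CC[C@@H]31)C=C[C@H](COCc4ccccc4)[C@]2(C(=O)O)CC[C@@H](O[Si](C)(C)C(C)(C)C)[C@H](C)CN(Cc4ccccc4)C(=O)OCc4ccccc4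
F7 | step 19 | dilithium enolate carboxylate of F6 | COC([O-])=C1C[C@@]2(C(=O)OC)C3=C(CC[C@@H]31)C=C[C@H](COCc4ccccc4)[C@]2(C([O-])=O)CC[C@@H](O[Si](C)(C)C(C)(C)C)[C@H](C)CN(Cc4ccccc4)C(=O)OCc4ccccc4.[Li+].[Li+]
F8 | step 3 | vinyl ketone (vinyl group trans to the CH2CO2tBu arm) | COC(=O)[C@]1(CC(=O)OC(C)(C)C)C[C@H](C=C)CC1=O
F9 | step 3 | keto triester | COC(=O)[C@]1(CC(=O)OC(C)(C)C)C[C@H](C(=O)OC)CC1=O
F10 | step 3 | lithium enolate of F9 | COC(=O)[C@]1(CC(=O)OC(C)(C)C)C[C@H](C(=O)OC)C=C1[O-].[Li+]
F11 | step 25 | sulfonamide aldehyde | COC(=O)[C@@H]1C[C@@]2(C(=O)OC)C3=C(CC[C@@H]31)CC[C@H](C=O)[C@]2(COC(C)=O)CC[C@@H](O[Si](C)(C)C(C)(C)C)[C@H](C)CNS(=O)(=O)c4ccccc4[N+](=O)[O-]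
F12 | step 25 | amino aldehyde | COC(=O)[C@@H]1C[C@@]2(C(=O)OC)C3=C(CC[C@@H]31)CC[C@H](C=O)[C@]2(COC(C)=O)CC[C@@H](O[Si](C)(C)C(C)(C)C)[C@H](C)CN
F13 | step 25 | nine-membered cyclic imine | COC(=O)[C@@H]1C[C@@]2(C(=O)OC)C3=C(CC[C@@H]31)CC[C@@H]4C=NC[C@@H](C)[C@H](O[Si](C)(C)C(C)(C)C)CC[C@]24COC(C)=O
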